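**Retrosynthetic overview**
1. The only ring, the furan-2(5H)-one, is closed last. Cutting C3=C4 and O1–C5 gives an α-keto ester (C2, C3 and the acetoxybutyl arm) and a 1-bromo-3-iodoacetone enol silane (C4, C5 and the exocyclic CHI carbon).
2. Enabling feature: C5 is a latent ketone carbon lying 1,4 to the lactone carbonyl C2, flanked by the brominated carbon C4 and the iodinated exocyclic carbon. The enol lactone C3=C4–C5(=CHI)–O1 is therefore the twofold dehydration product of an aldol between a C3 keto group and the CHBr carbon of that haloketone, followed by 5-exo lactol closure.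
3. The C1' stereocentre is set first by a catalytic asymmetric aldol addition of tert-butyl diazoacetate to butanal. Acetylation and oxidation of the diazo carbon give the α-keto ester, and the tert-butyl ester is a latent acid that the key step unmasks.
4. The C4–C5–C6 partner comes from 1,3-dibromoacetone by silyl enol ether formation and halide exchange at the allylic bromide.
5. Ring order: no ring exists before step 6, which forms the furanone ring and both of its C=C bonds.

Key step: step 6

Remark: ring atoms are numbered O1, C2 (carbonyl), C3, C4, C5, with C6 the exocyclic carbon and C1' the carbinol carbon; the ProPhenol antipode that delivers the 3R carbinol is assumed to be chosen by the usual model of the catalyst.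

Step 1
Reactants: 1 tert-butyl diazoacetate; 2 butanal
Product: 3 tert-butyl (3R)-2-diazo-3-hydroxyhexanoate
Conditions: Bu2Mg (10 mol%), ProPhenol ligand (5 mol%, antipode giving 3R), cis-cyclopentane-1,2-diol (5 mol%), THF, −20 °C
Reagents that add atoms: none
Why: Direct asymmetric aldol addition of the diazo ester C–H to the aldehyde under dinuclear magnesium–ProPhenol catalysis; the chiral pocket of the catalyst selects the aldehyde face and so sets the C3 (later C1') stereocentre.

Step 2
Reactants: 3 tert-butyl (3R)-2-diazo-3-hydroxyhexanoate
Product: 4 tert-butyl (3R)-3-(acetyloxy)-2-diazohexanoate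
Conditions: Ac2O, pyridine, DMAP (cat.), CH2Cl2, 0 °C
Reagents that add atoms: acetic anhydride, CC(=O)OC(C)=O
Why: DMAP-catalysed O-acylation of a secondary alcohol; the C–O bond of the stereocentre is not touched and diazo esters tolerate these conditions.

Step 3
Reactants: 4 tert-butyl (3R)-3-(acetyloxy)-2-diazohexanoate
Product: 5 tert-butyl (3R)-3-(acetyloxy)-2-oxohexanoate
Conditions: dimethyldioxirane, acetone, 0 °C to rt; dried azeotropically before use
Reagents that add atoms: dimethyldioxirane, CC1(C)OO1
Why: Dioxirane oxidation of a diazo carbon to a ketone with loss of N2; the medium is neutral and non-enolising, so the stereocentre, now α to a ketone, should not epimerise.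

Step 4
Reactants: 6 1,3-dibromoacetone
Product: 7 tert-butyl{[(1Z)-1,3-dibromoprop-1-en-2-yl]oxy}dimethylsilane
Conditions: TBSOTf, iPr2NEt, CH2Cl2, −78 to 0 °C
Reagents that add atoms: tert-butyldimethylsilyl trifluoromethanesulfonate, CC(C)(C)[Si](C)(C)OS(=O)(=O)C(F)(F)F
Why: Soft enolisation and O-silylation of a ketone; the ketone is symmetric, so only one regioisomer can form, and the hindered base limits N-alkylation. The enol ether geometry is of no consequence later.

Step 5
Reactants: 7 tert-butyl{[(1Z)-1,3-dibromoprop-1-en-2-yl]oxy}dimethylsilane
Product: 8 tert-butyl{[(1Z)-1-bromo-3-iodoprop-1-en-2-yl]oxy}dimethylsilane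
Conditions: NaI, acetone, rt, dark; used crude
Reagents that add atoms: sodium iodide, [Na+].[I-]
Why: Finkelstein SN2 exchange at the allylic sp3 C–Br bond, driven by precipitation of NaBr; the vinylic C–Br bond is inert to iodide.

Step 6
Reactants: 5 tert-butyl (3R)-3-(acetyloxy)-2-oxohexanoate; 8 tert-butyl{[(1Z)-1-bromo-3-iodoprop-1-en-2-yl]oxy}dimethylsilane
Product: 11 (1R)-1-[(5Z)-4-bromo-5-(iodomethylidene)-2-oxo-2,5-dihydrofuran-3-yl]butyl acetate, via aldol adduct 9 (not isolated), via hydroxy lactol 10 (not isolated)
Conditions: TiCl4 (precomplexed to 5), CH2Cl2, −78 to −40 °C; then TFA, 0 °C to rt; then P2O5, 40 °C, dark (one flask)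
Reagents that add atoms: none
Why: Titanium chelation of the 1,2-dicarbonyl of 5 makes the ketone the only electrophile, and enol silane 8 can attack only through its CHBr carbon, so the Mukaiyama aldol addition forms the C3–C4 bond with bromine and the iodomethyl group already in place. Trifluoroacetic acid then frees the carboxylic acid from the tert-butyl ester, and its oxygen adds to the C5 ketone lying 1,4 to it in a 5-exo-trig closure that forms the O1–C5 bond of the only ring. Acid-mediated β-elimination of the tertiary aldol hydroxyl gives the C3=C4 double bond, and ionisation of the lactol at C5 with loss of a proton from the iodomethyl group gives the exocyclic alkene, P2O5 taking up both equivalents of water. The closest known reaction types are the Mukaiyama aldol addition of enol silanes to α-keto esters and the acid cyclodehydration of brominated 4-oxo acids to 5-(halomethylidene)furan-2(5H)-ones. The two stereocentres created in the aldol are destroyed again, the C1' centre is safe because its neighbouring ketone is consumed at −78 °C before acid is added, and the Z geometry should follow from thermodynamic control through reversible protonation at the exocyclic carbon, which puts iodine syn to O1 and away from the C4 bromine. The step needs C-attack of the enol silane without ionisation of its allylic iodide, which precomplexation of TiCl4 with 5 and the low temperature should secure.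

**Compound list**
1 | tert-butyl diazoacetate | CC(C)(C)OC(=O)C=[N+]=[N-] | starting material
2 | butanal | CCCC=O | starting material
3 | tert-butyl (3R)-2-diazo-3-hydroxyhexanoate | CCC[C@@H](O)C(=[N+]=[N-])C(=O)OC(C)(C)C | intermediate
4 | tert-butyl (3R)-3-(acetyloxy)-2-diazohexanoate | CCC[C@@H](OC(C)=O)C(=[N+]=[N-])C(=O)OC(C)(C)C | intermediate
5 | tert-butyl (3R)-3-(acetyloxy)-2-oxohexanoate | CCC[C@@H](OC(C)=O)C(=O)C(=O)OC(C)(C)C | intermediate
6 | 1,3-dibromoacetone | BrCC(=O)CBr | starting material
7 | tert-butyl{[(1Z)-1,3-dibromoprop-1-en-2-yl]oxy}dimethylsilane | Br/C=C(/CBr)O[Si](C)(C)C(C)(C)C | intermediate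
8 | tert-butyl{[(1Z)-1-bromo-3-iodoprop-1-en-2-yl]oxy}dimethylsilane | Br/C=C(/CI)O[Si](C)(C)C(C)(C)C | intermediate
9 | tert-butyl 2-[(1R)-1-(acetyloxy)butyl]-3-bromo-2-hydroxy-5-iodo-4-oxopentanoate (aldol adduct, diastereomer mixture at C2 and C3) | CCC[C@@H](OC(C)=O)C(O)(C(Br)C(=O)CI)C(=O)OC(C)(C)C | intermediate
10 | (1R)-1-[4-bromo-3,5-dihydroxy-5-(iodomethyl)-2-oxooxolan-3-yl]butyl acetate (hydroxy lactol, diastereomer mixture in the ring) | CCC[C@@H](OC(C)=O)C1(O)C(Br)C(O)(CI)OC1=O | intermediate
11 | (1R)-1-[(5Z)-4-bromo-5-(iodomethylidene)-2-oxo-2,5-dihydrofuran-3-yl]butyl acetate | CCC[C@@H](OC(C)=O)C1=C(Br)/C(=C/I)OC1=O | target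

**Step count and risks**
Total steps: 6. Longest linear sequence: 4 (steps 1, 2, 3, 6); steps 4 and 5 form the second branch.

Step 6 is the most likely to fail. The enol silane may not add to the hindered, chelated ketone, or its allylic iodide may ionise. In the acid stage the aldol adduct may revert by retro-aldol cleavage, or the acetyl group may migrate to the tertiary hydroxyl before dehydration. The fallback sets out from 5 and returns at 11. Wittig olefination of 5 with 1-bromo-1-(triphenylphosphoranylidene)propan-2-one (toluene, 90 °C) should give tert-butyl (2E)-2-[(1R)-1-(acetyloxy)butyl]-3-bromo-4-oxopent-2-enoate F1, so the C3=C4 bond is made without a tertiary carbinol; any Z isomer should equilibrate under the later acid. Acid-mediated α-iodination at its single enolisable position, the methyl ketone (I2, CuO, MeOH), should give tert-butyl (2E)-2-[(1R)-1-(acetyloxy)butyl]-3-bromo-5-iodo-4-oxopent-2-enoate F2. TFA and then P2O5 should cleave the ester and cyclodehydrate F2 to 11.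

Step 5 is the second risk. The halide exchange may be accompanied by desilylation, and the light- and acid-sensitive allylic iodide may decompose on concentration. The fallback sets out from 5 and returns at 11, with iodine introduced after ring formation. Commercial bromoacetone is converted (TMSOTf, iPr2NEt) into {[(1Z)-1-bromoprop-1-en-2-yl]oxy}trimethylsilane F3. F3 is combined with 5 under the conditions of step 6 to give (1R)-1-(4-bromo-5-methylidene-2-oxo-2,5-dihydrofuran-3-yl)butyl acetate F4. Addition of ICl (CH2Cl2, −78 °C) to the exocyclic enol-ester alkene should give (1R)-1-[4-bromo-5-chloro-5-(iodomethyl)-2-oxo-2,5-dihydrofuran-3-yl]butyl acetate F5, and Et3N should eliminate HCl to give 11, the Z isomer being favoured thermodynamically.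

Step 1 is the third risk. Enantiofacial discrimination may be insufficient with a small unbranched aldehyde and the bulkier tert-butyl ester. The fallback sets out from 1 and 2 and returns at 4. A DBU-catalysed aldol addition gives rac-tert-butyl 2-diazo-3-hydroxyhexanoate F6. Lipase-catalysed kinetic resolution (Burkholderia cepacia lipase, vinyl acetate, MTBE, 30 °C) should acylate the R enantiomer by the usual size rule for secondary alcohols, with the diazo ester arm as the large group, and so give 4 directly; the unreacted S alcohol is separated.

**Further compounds**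
F1 | step 6 | tert-butyl (2E)-2-[(1R)-1-(acetyloxy)butyl]-3-bromo-4-oxopent-2-enoate | CCC[C@@H](OC(C)=O)/C(C(=O)OC(C)(C)C)=C(\Br)C(C)=O
F2 | step 6 | tert-butyl (2E)-2-[(1R)-1-(acetyloxy)butyl]-3-bromo-5-iodo-4-oxopent-2-enoate | CCC[C@@H](OC(C)=O)/C(C(=O)OC(C)(C)C)=C(\Br)C(=O)CI
F3 | step 5 | {[(1Z)-1-bromoprop-1-en-2-yl]oxy}trimethylsilane | Br/C=C(/C)O[Si](C)(C)C
F4 | step 5 | (1R)-1-(4-bromo-5-methylidene-2-oxo-2,5-dihydrofuran-3-yl)butyl acetate | CCC[C@@H](OC(C)=O)C1=C(Br)C(=C)OC1=O
F5 | step 5 | (1R)-1-[4-bromo-5-chloro-5-(iodomethyl)-2-oxo-2,5-dihydrofuran-3-yl]butyl acetate | CCC[C@@H](OC(C)=O)C1=C(Br)C(Cl)(CI)OC1=O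
F6 | step 1 | rac-tert-butyl 2-diazo-3-hydroxyhexanoate | CCCC(O)C(=[N+]=[N-])C(=O)OC(C)(C)C
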